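**Retrosynthetic overview**
1. Target 5 ⇒ 4: the last C–Br bond, made at the only free CH of one ring of the symmetrical tetrabromo bis-catechol 4.
2. 4 ⇒ 2 (key step): both new aryl C–O bonds, made by ortho-ipso oxygenation of tetrabromobisphenol F with a 1,2-bromine shift; this also sets the 3,6-dibromocatechol pattern of each ring.
3. 2 ⇒ 1: fourfold ortho-bromination of bisphenol F.
4. No ring is formed and no C–C bond is made; both benzene rings and the CH2 bridge are bought intact in 1.

Assumption: the target has no stereocentre and is achiral, so the structure given is its only stereoisomer and no stereocontrol is needed.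

**Route**

Step 1
Reactants: 1 bisphenol F (4,4'-methylenediphenol)
Product: 2 4,4'-methylenebis(2,6-dibromophenol)
Conditions: Br2 (4.1 equiv), AcOH/H2O, 15 °C → rt
Reagents that add atoms: bromine, BrBr
Why: Electrophilic aromatic bromination directed by each phenolic OH goes only to the four ortho positions, because the para position carries the CH2 bridge and the meta positions are unactivated; no stereocentre is formed.

Step 2
Reactants: 2 4,4'-methylenebis(2,6-dibromophenol)
Product: 4 4,4'-methylenebis(3,6-dibromobenzene-1,2-diol), via tetrabromo bis-o-quinone 3 (not isolated)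
Conditions: IBX (2.2 equiv), CF3CO2H/CH2Cl2 (1:4), 4 Å MS, 0 °C → rt; then Na2S2O4, H2O/EtOAc, 0 °C
Reagents that add atoms: IBX (1-hydroxy-1λ5,2-benziodoxol-3(1H)-one 1-oxide), O=C1OI(=O)(O)c2ccccc12
Why: Proposed new method: each 2,6-dibromophenol ring binds IBX as an aryloxy-iodane of pentavalent iodine whose iodyl oxygen can be delivered by [2,3]-sigmatropic shift only to a bromine-bearing ortho carbon, giving a 6-bromo-6-(iodanyloxy)cyclohexa-2,4-dienone of trivalent iodine; its CF3CO2H-protonated form carries positive charge on the adjacent ring CH, so a 1,2-bromonium (NIH-type) shift to that carbon leaves an oxygen-stabilised cation that rearomatises by proton loss, the catechol–iodane collapses to o-quinone 3 and 2-iodobenzoic acid, and Na2S2O4 reduces 3 to 4, so the new C–O bond stands where the bromine was and the bromine one carbon further on; the closest known reaction types are the IBX ortho-oxygenation of phenols to o-quinones with reductive work-up (including hydroxylative dearomatisation at substituted ortho carbons), the NIH shift of halogen in arene hydroxylation and the acid-catalysed 1,2-bromine shift of bromocyclohexadienones (dienone–phenol rearrangement); no stereocentre is formed.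

Step 3
Reactants: 4 4,4'-methylenebis(3,6-dibromobenzene-1,2-diol)
Product: 5 3,4,6-tribromo-5-[(2,5-dibromo-3,4-dihydroxyphenyl)methyl]benzene-1,2-diol
Conditions: Br2 (1.0 equiv, slow addition), AcOH, 15 °C
Reagents that add atoms: bromine, BrBr
Why: Electrophilic aromatic bromination can only enter the single free CH of a ring (para to one OH), and a second bromination on the other ring is slowed because it would give a diarylmethane with four ortho bromines, so monobromination should be favoured beyond the statistical ratio; no stereocentre is formed.

**Compound list**
1 | bisphenol F (4,4'-methylenediphenol) | Oc1ccc(Cc2ccc(O)cc2)cc1 | starting material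
2 | 4,4'-methylenebis(2,6-dibromophenol) | Oc1c(Br)cc(Cc2cc(Br)c(O)c(Br)c2)cc1Br | intermediate
3 | 4,4'-methylenebis(3,6-dibromocyclohexa-3,5-diene-1,2-dione) (tetrabromo bis-o-quinone, not isolated) | O=C1C(=O)C(Br)=C(CC2=C(Br)C(=O)C(=O)C(Br)=C2)C=C1Br | intermediate
4 | 4,4'-methylenebis(3,6-dibromobenzene-1,2-diol) | Oc1c(O)c(Br)c(Cc2cc(Br)c(O)c(O)c2Br)cc1Br | intermediate
5 | 3,4,6-tribromo-5-[(2,5-dibromo-3,4-dihydroxyphenyl)methyl]benzene-1,2-diol (CNP0260137.0) | Oc1c(Br)cc(Cc2c(Br)c(O)c(O)c(Br)c2Br)c(Br)c1O | target

**Totals and risks**
Total step count: 3. Longest linear sequence: 3.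

Most likely to fail, first: step 2, the proposed new step. Three failure modes are foreseen:
- The gem-bromo dienone may be hydrolysed to a 3-bromo-o-quinone and HBr before the bromine shifts; bromide then adds 1,4 and gives the 5,6-dibromo isomer.
- The doubly benzylic CH2 may be oxidised through a p-quinone methide.
- The electron-poor phenol may bind or transfer oxygen too slowly.

The fallback uses known chemistry, sets out from 2 and comes back at 4. Compound 2 is heated with aqueous NaOH and catalytic Cu2O at 100 °C under argon. This phenoxide-assisted Ullmann-type hydroxylation replaces one ortho bromine per ring by OH, as in the conversion of 5-bromovanillin to 5-hydroxyvanillin. The resulting trianionic catecholate rings resist a second exchange, so the product is 5,5'-methylenebis(3-bromobenzene-1,2-diol) F1. Amine-directed ortho-bromination (Br2/tert-butylamine, 2.1 equiv, toluene/CH2Cl2, −78 °C) then delivers bromine from the hydrogen-bonded N-bromoamine to the position between the new OH and the CH2 bridge of each ring, giving 4.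

Second: step 3. The risks are over-bromination to the hexabromide, leaving a mixture of 4, 5 and hexabromide to be separated by reversed-phase chromatography with recycling of 4, and para-ipso attack that cleaves the bridge. The fallback reverses the polarity of bromine; it sets out from 4 and comes back at 5. Compound 4 is oxidised with Ag2O (1.0 equiv, Et2O, rt) to the mono-o-quinone 3,6-dibromo-4-[(2,5-dibromo-3,4-dihydroxyphenyl)methyl]cyclohexa-3,5-diene-1,2-dione F2. HBr (1.0 equiv, in AcOH, 0 °C) is then added. Bromide undergoes conjugate 1,4-addition at the only ring CH of the quinone ring and tautomerisation gives 5. The number of bromines introduced is capped by the oxidant, not by an electrophile.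

Third: step 1. The risk is para-ipso bromodealkylation, which would cut the CH2 bridge. The fallback puts oxygen in before bromine; it sets out from 1 and comes back at 4, bypassing 2 and 3. Casnati–Skattebøl ortho-formylation of 1 (MgCl2, Et3N, paraformaldehyde, MeCN, reflux) gives 5,5'-methylenebis(2-hydroxybenzaldehyde) F3. Dakin oxidation (H2O2, NaOH, H2O/THF, 0 °C) gives 4,4'-methylenebis(benzene-1,2-diol) F4. Fourfold amine-directed ortho-bromination (Br2/tert-butylamine, 4.2 equiv, toluene/CH2Cl2, −78 °C) places bromine next to each OH and gives 4. The open para CH of each ring in F4 is the main hazard of this last operation.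

**Further compounds**
F1 | step 2 | 5,5'-methylenebis(3-bromobenzene-1,2-diol) | Oc1cc(Cc2cc(O)c(O)c(Br)c2)cc(Br)c1O
F2 | step 3 | 3,6-dibromo-4-[(2,5-dibromo-3,4-dihydroxyphenyl)methyl]cyclohexa-3,5-diene-1,2-dione | O=C1C(=O)C(Br)=C(Cc2cc(Br)c(O)c(O)c2Br)C=C1Br
F3 | step 1 | 5,5'-methylenebis(2-hydroxybenzaldehyde) | O=Cc1cc(Cc2ccc(O)c(C=O)c2)ccc1O
F4 | step 1 | 4,4'-methylenebis(benzene-1,2-diol) | Oc1ccc(Cc2ccc(O)c(O)c2)cc1O
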